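Ring A of the aristolane core (C5–C6–C7–C8–C9–C10) is cut across C5–C6 and C7–C8. The key step exploits the 1,4-relationship between the quaternary C5 and the carbonyl carbon C8 across the C6–C7 edge, the edge that carries the cyclopropane. A Diels–Alder reaction of a ring B 1-ethoxydiene (C8=C9–C10=C5, two steps from 2-methylcyclohexenone) with phenyl vinyl sulfoxide as acetylene equivalent forms both bonds at once and sets C5 against the C4 methyl. Isopropylidene transfer to the resulting C6=C7 enone gives aristolone. Oxidation to the 1(10)-ene-8,9-dione, annulation of the acylphloroglucinol across C1/C10 and a Claisen–Schmidt condensation finish the target.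

Key step: step 3

Remark on numbering: the terpene part is numbered as an aristolane: C1 (benzylic CH), C2, C3, C4 (CH–CH3), C5 (quaternary C–CH3), C6 and C7 (cyclopropane CH), C8 (ketone next to the cyclopropane), C9 (second ketone), C10 (O-bearing quaternary carbon), C11 (C(CH3)2). Ring A is C5 to C10, ring B is C10 and C1 to C5, and the β-face is the face of the methyl groups at C4 and C5.

Assumption: phenyl vinyl sulfoxide is used as the racemate, so cycloadduct 8 is a mixture at sulfur and at C7; both centres vanish in the elimination and are left open in its SMILES. The C9 configuration drawn for 13 and F2 is the expected one and has no consequence.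

Step 1
Reactants: 1 2-methylcyclohex-2-en-1-one
Product: 4 (R)-2,3-dimethylcyclohex-1-en-1-yl trifluoromethanesulfonate, via dimethylaluminium enolate 2 (not isolated), via lithium aluminate enolate 3 (not isolated)
Conditions: Me3Al, Cu(O2CC4H3S) (copper thiophene-2-carboxylate, 2 mol %), chiral phosphoramidite ligand (4 mol %), Et2O, −30 °C; then MeLi, THF, −30 °C; then PhNTf2, −30 °C to rt
Reagents that add atoms: trimethylaluminium C[Al](C)C; N-phenylbis(trifluoromethanesulfonimide) O=S(=O)(N(c1ccccc1)S(=O)(=O)C(F)(F)F)C(F)(F)F
Why: Copper-catalysed asymmetric conjugate addition of the methyl group creates the C4 stereocentre (R, face chosen by the ligand enantiomer), and O-triflation of the regiodefined enolate, activated as its aluminate, fixes the tetrasubstituted C10=C5 double bond.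

Step 2
Reactants: 4 (R)-2,3-dimethylcyclohex-1-en-1-yl trifluoromethanesulfonate; 5 (E)-2-(2-ethoxyvinyl)-4,4,5,5-tetramethyl-1,3,2-dioxaborolane
Product: 6 (R)-1-[(E)-2-ethoxyvinyl]-2,3-dimethylcyclohex-1-ene
Conditions: Pd(PPh3)4 (5 mol %), K3PO4, 1,4-dioxane/H2O, 80 °C
Reagents that add atoms: none
Why: Suzuki–Miyaura coupling of the vinyl triflate with the E-vinylboronate should proceed with retention of both alkene geometries and give the 1-ethoxydiene without touching C4.

Step 3
Reactants: 6 (R)-1-[(E)-2-ethoxyvinyl]-2,3-dimethylcyclohex-1-ene; 7 phenyl vinyl sulfoxide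
Product: 9 (2S,4aR,5R)-2-ethoxy-4a,5-dimethyl-2,4a,5,6,7,8-hexahydronaphthalene, via sulfoxide cycloadduct 8 (not isolated)
Conditions: toluene, NaHCO3 (solid, 0.2 equiv), 115 °C, sealed tube
Reagents that add atoms: none
Why: A thermal normal-demand Diels–Alder reaction joins the CH2 carbon of the vinyl sulfoxide to the nucleophilic diene terminus C5 and the sulfinyl-bearing carbon to C8 (the orientation dictated by the 1-ethoxy donor); cycloadduct 8 then loses benzenesulfenic acid by syn elimination towards C6–H, not towards the oxygen-bearing C8–H, so the sulfoxide acts as an acetylene equivalent. The closest known reaction type is the cycloaddition of 1-vinyl-2-methylcyclohexenes with activated two-carbon dienophiles, which builds a quaternary ring-fusion carbon in the same way; 3,3-dimethylcyclopropene is not used as the two-carbon unit because its syn methyl group would collide with the inside C5 methyl of this diene terminus in either approach. Ring A closes as a six-membered ring by concerted suprafacial [4+2] cycloaddition, with C5–C6 and C7–C8 made together. The quaternary centre C5 is controlled by the C4 methyl group, which sits pseudoaxial to escape A(1,2) strain with the C5 methyl and sends the dienophile to the opposite face, giving the cis-4,5-dimethyl relationship. The temporary C8 centre follows from the E-enol ether geometry (ethoxy trans to the C5 methyl) and is removed in step 4. The step needs facial selectivity at C5 and regioselectivity in cycloaddition and elimination: the allylic methyl secures the first, the alkoxy donor the second.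

Step 4
Reactants: 9 (2S,4aR,5R)-2-ethoxy-4a,5-dimethyl-2,4a,5,6,7,8-hexahydronaphthalene
Product: 10 (4aR,5R)-4a,5-dimethyl-5,6,7,8-tetrahydronaphthalen-2(4aH)-one
Conditions: DDQ (1.2 equiv), CH2Cl2/pH 7 phosphate buffer, 0 °C to rt
Reagents that add atoms: water O
Why: DDQ should abstract hydride from the doubly allylic, oxygen-bearing C8–H and water converts the oxocarbenium ion through its hemiketal into the cross-conjugated dienone (oxidative cleavage of an allylic ether); the quaternary C5 rules out aromatisation and the temporary C8 centre disappears.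

Step 5
Reactants: 10 (4aR,5R)-4a,5-dimethyl-5,6,7,8-tetrahydronaphthalen-2(4aH)-one
Product: 11 aristolone, (1aR,7R,7aR,7bS)-1,1,7,7a-tetramethyl-1,1a,4,5,6,7,7a,7b-octahydro-2H-cyclopropa[a]naphthalen-2-one (aristol-9-en-8-one)
Conditions: isopropyldiphenylsulfonium tetrafluoroborate, LiN(iPr)2, DME, −78 °C; then 10, −78 to −20 °C
Reagents that add atoms: isopropyldiphenylsulfonium tetrafluoroborate CC(C)[S+](c1ccccc1)c1ccccc1.F[B-](F)(F)F
Why: Isopropylidene transfer of Corey–Chaykovsky type: the sulfur ylide should add in conjugate fashion to C6 of the less substituted enone from the face opposite the angular C5 methyl and the enolate closes the cyclopropane at C7 with loss of diphenyl sulfide, which sets C6 and C7 cis to each other and anti to both methyl groups.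

Step 6
Reactants: 11 aristolone
Product: 13 (9S)-9-hydroxyaristol-1(10)-en-8-one (hydroxyl anti to the cyclopropane), via potassium dienolate 12 (not isolated)
Conditions: KN(SiMe3)2, THF, −78 to 0 °C; then 2-(benzenesulfonyl)-3-phenyloxaziridine, −78 °C; AcOH quench
Reagents that add atoms: 2-(benzenesulfonyl)-3-phenyloxaziridine O=S(=O)(c1ccccc1)N1OC1c1ccccc1
Why: Because the α′ position C7 is a cyclopropane CH, the base should remove a γ-hydrogen at C1 and the extended dienolate is hydroxylated at its α-carbon C9 (Davis oxidation) with the double bond moving to C1=C10; the C9 centre, expected anti to the cyclopropane, is erased in step 7.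

Step 7
Reactants: 13 (9S)-9-hydroxyaristol-1(10)-en-8-one
Product: 14 aristol-1(10)-ene-8,9-dione, (1aR,7R,7aR,7bS)-1,1,7,7a-tetramethyl-1a,5,6,7,7a,7b-hexahydro-1H-cyclopropa[a]naphthalene-2,3-dione
Conditions: Dess–Martin periodinane, CH2Cl2, 0 °C to rt
Reagents that add atoms: none
Why: Dess–Martin oxidation of the secondary α-ketol should give the conjugated ene-dione without migration of the alkene.

Step 8
Reactants: 14 aristol-1(10)-ene-8,9-dione; 15 1-(2,6-dihydroxy-4-methoxyphenyl)ethan-1-one
Product: 18 7-acetyl-6-hydroxy-4-methoxy-2,3-dihydrobenzofuran cis-fused on the β-face through O1–C2 to C10 and through C3 to C1 of aristolane-8,9-dione, via Michael adduct 16 (not isolated), via enediol 17 (not isolated)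
Conditions: HFIP, 23 °C; then evaporation, Cu(OAc)2 (2.2 equiv), AcOH, 60 °C, argon
Reagents that add atoms: none
Why: Friedel–Crafts-type Michael addition of the symmetric acylphloroglucinol carbon to C1 (stereoelectronically preferred axial attack on the β-face) gives diosphenol 16, its neighbouring phenol oxygen adds in 5-exo oxa-Michael fashion to C10 on the same face (the α-face of C10 is shielded by the inward methyl of the cyclopropane), and Cu(OAc)2 oxidises enediol 17 to the 1,2-dione as in the classical acyloin oxidation, which locks the cis-fused dihydrobenzofuran and sets C1 and C10.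

Step 9
Reactants: 18 the dihydrobenzofuran methyl ketone; 19 4-methoxybenzaldehyde
Product: 20 CNP0121765.1, the 7-[(E)-3-(4-methoxyphenyl)prop-2-enoyl] analogue of 18
Conditions: KOH, EtOH, 0 °C to rt; dilute HCl work-up
Reagents that add atoms: none
Why: Claisen–Schmidt aldol condensation of the methyl ketone with E1cB dehydration should give the E-enone; the dione has no enolisable hydrogen, and a 2′-hydroxy-6′-alkoxychalcone is stable as the hydrogen-bonded open form.

Compound list
1 | 2-methylcyclohex-2-en-1-one | CC1=CCCCC1=O | starting material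
2 | dimethylaluminium (R)-2,3-dimethylcyclohex-1-en-1-olate | C[Al](C)OC1=C(C)[C@H](C)CCC1 | intermediate
3 | lithium trimethylaluminate of the same (R)-enolate | [Li+].C[Al-](C)(C)OC1=C(C)[C@H](C)CCC1 | intermediate
4 | (R)-2,3-dimethylcyclohex-1-en-1-yl trifluoromethanesulfonate | O=S(=O)(OC1=C(C)[C@H](C)CCC1)C(F)(F)F | intermediate
5 | (E)-2-(2-ethoxyvinyl)-4,4,5,5-tetramethyl-1,3,2-dioxaborolane | CCO/C=C/B1OC(C)(C)C(C)(C)O1 | starting material
6 | (R)-1-[(E)-2-ethoxyvinyl]-2,3-dimethylcyclohex-1-ene | CCO/C=C/C1=C(C)[C@H](C)CCC1 | intermediate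
7 | phenyl vinyl sulfoxide (racemic) | C=CS(=O)c1ccccc1 | starting material
8 | sulfoxide cycloadduct: 2-ethoxy-4a,5-dimethyl-3-(phenylsulfinyl)-2,3,4,4a,5,6,7,8-octahydronaphthalene, methyls cis, ethoxy trans to the 4a-methyl, mixture at C3 and sulfur | CCO[C@H]1C(S(=O)c2ccccc2)C[C@@]2(C)[C@H](C)CCCC2=C1 | intermediate
9 | (2S,4aR,5R)-2-ethoxy-4a,5-dimethyl-2,4a,5,6,7,8-hexahydronaphthalene | CCO[C@H]1C=C[C@@]2(C)[C@H](C)CCCC2=C1 | intermediate
10 | (4aR,5R)-4a,5-dimethyl-5,6,7,8-tetrahydronaphthalen-2(4aH)-one | O=C1C=C[C@@]2(C)[C@H](C)CCCC2=C1 | intermediate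
11 | aristolone, (1aR,7R,7aR,7bS)-aristol-9-en-8-one | O=C1C=C2CCC[C@@H](C)[C@]2(C)[C@H]2[C@@H]1C2(C)C | intermediate
12 | potassium dienolate of aristolone (C8 enolate, C8=C9 and C10=C1) | [K+].[O-]C1=CC2=CCC[C@@H](C)[C@]2(C)[C@H]2[C@@H]1C2(C)C | intermediate
13 | (9S)-9-hydroxyaristol-1(10)-en-8-one | O=C1[C@@H](O)C2=CCC[C@@H](C)[C@]2(C)[C@H]2[C@@H]1C2(C)C | intermediate
14 | aristol-1(10)-ene-8,9-dione | O=C1C(=O)C2=CCC[C@@H](C)[C@]2(C)[C@H]2[C@@H]1C2(C)C | intermediate
15 | 1-(2,6-dihydroxy-4-methoxyphenyl)ethan-1-one | CC(=O)c1c(O)cc(OC)cc1O | starting material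
16 | Michael adduct: 1β-(3-acetyl-2,4-dihydroxy-6-methoxyphenyl)-9-hydroxyaristol-9-en-8-one (diosphenol form) | CC(=O)c1c(O)cc(OC)c([C@H]2CC[C@@H](C)[C@]3(C)[C@H]4[C@@H](C(=O)C(O)=C23)C4(C)C)c1O | intermediate
17 | enediol: ring-closed 8,9-dihydroxy-8-ene form of 18 | CC(=O)c1c(O)cc(OC)c2c1O[C@]13C(O)=C(O)[C@@H]4[C@@H](C4(C)C)[C@@]1(C)[C@H](C)CC[C@H]23 | intermediate
18 | 7-acetyl-6-hydroxy-4-methoxy-2,3-dihydrobenzofuran β-cis-fused to C10 (O) and C1 (C) of aristolane-8,9-dione | CC(=O)c1c(O)cc(OC)c2c1O[C@]13C(=O)C(=O)[C@@H]4[C@@H](C4(C)C)[C@@]1(C)[C@H](C)CC[C@H]23 | intermediate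
19 | 4-methoxybenzaldehyde | COc1ccc(C=O)cc1 | starting material
20 | CNP0121765.1 | COc1ccc(/C=C/C(=O)c2c(O)cc(OC)c3c2O[C@]24C(=O)C(=O)[C@@H]5[C@@H](C5(C)C)[C@@]2(C)[C@H](C)CC[C@H]34)cc1 | target

Total step count: 9. Longest linear sequence: 9 steps (1 to 20).

Steps most likely to fail

Step 3. The cycloaddition at the hindered tetrasubstituted diene terminus may be slow, which would leave time for thermal isomerisation of the diene (1,5-hydrogen shift from the inside methyl) or acid-induced loss of ethanol. Fallback: from diene 6, the far more reactive alkyne dienophile ethynyl p-tolyl sulfone (toluene, 60 °C) would give the cyclohexadiene directly as vinyl sulfone F1. The same two bonds are made in the cycloaddition and no elimination is needed. Reductive desulfonylation of F1 (sodium amalgam, Na2HPO4, MeOH, −20 °C) would come back to the route at 9.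

Step 8. The arene may add to C1 with poor facial selectivity, and the oxidative ring closure may be overtaken by oxidation of the diosphenol or of the phenol by the copper salt. Fallback: from 14 and 15 the annulation would be run in separate, redox-neutral stages. Michael adduct 16 would be isolated (Sc(OTf)3 cat., MeCN, 0 °C) and freed of its C1 epimer by chromatography. Ring closure without any oxidant (10-camphorsulfonic acid, CH2Cl2) would give α-ketol F2, and oxidation of its secondary alcohol with Dess–Martin periodinane would come back to the route at 18.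

Step 9. Hydroxide may attack the non-enolisable 1,2-dione (benzilic acid-type ring contraction) faster than the aldol condensation proceeds. Fallback: the chalcone would be completed before the dione ever meets base. 2′,6′-Dihydroxy-4,4′-dimethoxychalcone F3 would be made from 15 and 19 (KOH, aqueous EtOH) and added to ene-dione 14 in HFIP to give Michael adduct F4. The Cu(OAc)2/AcOH closure of step 8 would then pass through enediol F5 and come back to the route at the target 20.

Further compounds
F1 | step 3 | 3-(p-tolylsulfonyl) derivative of 9: 2-ethoxy-4a,5-dimethyl-3-(4-methylbenzenesulfonyl)-2,4a,5,6,7,8-hexahydronaphthalene, same spatial configuration as 9 | CCO[C@H]1C(S(=O)(=O)c2ccc(C)cc2)=C[C@@]2(C)[C@H](C)CCCC2=C1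
F2 | step 8 | α-ketol: 9-hydroxy-8-oxo analogue of 18 (C9 alcohol in place of the C9 ketone) | CC(=O)c1c(O)cc(OC)c2c1O[C@]13[C@@H](O)C(=O)[C@@H]4[C@@H](C4(C)C)[C@@]1(C)[C@H](C)CC[C@H]23
F3 | step 9 | 2′,6′-dihydroxy-4,4′-dimethoxychalcone | COc1ccc(/C=C/C(=O)c2c(O)cc(OC)cc2O)cc1
F4 | step 9 | Michael adduct of F3 at C1 of 14 (diosphenol form, aryl on the β-face) | COc1ccc(/C=C/C(=O)c2c(O)cc(OC)c([C@H]3CC[C@@H](C)[C@]4(C)[C@H]5[C@@H](C(=O)C(O)=C34)C5(C)C)c2O)cc1
F5 | step 9 | ring-closed enediol (8,9-dihydroxy-8-ene form of 20) | COc1ccc(/C=C/C(=O)c2c(O)cc(OC)c3c2O[C@]24C(O)=C(O)[C@@H]5[C@@H](C5(C)C)[C@@]2(C)[C@H](C)CC[C@H]34)cc1
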